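**Retrosynthetic overview**
1. Target ⇒ MOM removal ⇒ Diels–Alder [4+2] of a dehydroprenyl (2R,3R)-dihydroflavonol diene with a chromene 2'-hydroxychalcone; the methylcyclohexene is the last ring formed.
2. Diene ⇒ Suzuki coupling of a 5'-chloro-dihydroflavonol with a dienylboronate; the dihydroflavonol ring ⇒ acid cyclodehydration of an aryl threo-diol ketone.
3. Diol ketone ⇒ L-tartaric acid acetonide: one carboxyl is exchanged for the ring B aryl (decarboxylative arylation, trans), the other acylates the ring A aryllithium; tartrate is the only source of chirality.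
4. Chalcone ⇒ Claisen–Schmidt condensation of a 6-acetylchromene (2,4-dihydroxyacetophenone + prenal, condensation/oxa-6π electrocyclization) with 2,4-bis(MOM-oxy)benzaldehyde.
5. Ring order: pyran of the chromene → pyranone of the dihydroflavonol → cyclohexene.

Assumption: the SMILES is read as the all-trans (exo) adduct, cyclohexene centres R (aryl-bearing), R (aroyl-bearing), S (dihydroxyphenyl-bearing), with a (2R,3R)-trans-dihydroflavonol; MOMCl, pinacolborane and the catalysts are bought.

**Step 1**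
Reactants: 1 2,4-dihydroxyacetophenone; 2 3-methylbut-2-enal (prenal)
Product: 4 1-(5-hydroxy-2,2-dimethyl-2H-chromen-6-yl)ethan-1-one, via oxatriene 3 (not isolated)
Conditions: pyridine, 140 °C (sealed tube), 16 h
Reagents that add atoms: none
Why: Knoevenagel-type condensation at the carbon between the two phenol oxygens gives oxatriene 3, whose oxa-6π electrocyclization onto the non-chelated oxygen closes the 2,2-dimethylpyran ring; no stereocentre is formed.

**Step 2**
Reactants: 5 2,4-dihydroxybenzaldehyde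
Product: 6 2,4-bis(methoxymethoxy)benzaldehyde
Conditions: MOMCl (3 equiv), K2CO3 (4 equiv), acetone, reflux
Reagents that add atoms: chloromethyl methyl ether (MOMCl), COCCl
Why: Williamson-type O-alkylation masks both phenols so the aldehyde condenses cleanly under base and the phenols stay protected until the last step.

**Step 3**
Reactants: 4 1-(5-hydroxy-2,2-dimethyl-2H-chromen-6-yl)ethan-1-one; 6 2,4-bis(methoxymethoxy)benzaldehyde
Product: 7 (E)-3-[2,4-bis(methoxymethoxy)phenyl]-1-(5-hydroxy-2,2-dimethyl-2H-chromen-6-yl)prop-2-en-1-one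
Conditions: KOH, EtOH/H2O, rt, 36 h
Reagents that add atoms: none
Why: Claisen–Schmidt aldol condensation gives the E-enone under thermodynamic control and leaves the chelated chromene 5-OH free, as the cycloaddition needs.

**Step 4**
Reactants: 8 dimethyl (4R,5R)-2,2-dimethyl-1,3-dioxolane-4,5-dicarboxylate (dimethyl 2,3-O-isopropylidene-L-tartrate)
Product: 9 (4R,5R)-5-(methoxycarbonyl)-2,2-dimethyl-1,3-dioxolane-4-carboxylic acid
Conditions: KOH (1.0 equiv), MeOH, rt; then 1 M HCl, 0 °C, pH 3
Reagents that add atoms: potassium hydroxide, [K+].[OH-]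
Why: Mono-saponification of the C2-symmetric diester stops after one ester because the carboxylate deactivates the second; both tartrate stereocentres are untouched.

**Step 5**
Reactants: 10 4-chloro-2-iodophenol
Product: 11 4-chloro-2-iodo-1-(methoxymethoxy)benzene
Conditions: MOMCl (1.3 equiv), K2CO3 (2 equiv), acetone, rt
Reagents that add atoms: chloromethyl methyl ether (MOMCl), COCCl
Why: MOM protection (Williamson O-alkylation) removes the acidic, easily oxidised phenol before the photoredox coupling and the aryllithium step.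

**Step 6**
Reactants: 9 (4R,5R)-5-(methoxycarbonyl)-2,2-dimethyl-1,3-dioxolane-4-carboxylic acid (1.5 equiv); 11 4-chloro-2-iodo-1-(methoxymethoxy)benzene
Product: 12 methyl (4R,5S)-5-[5-chloro-2-(methoxymethoxy)phenyl]-2,2-dimethyl-1,3-dioxolane-4-carboxylate
Conditions: Ir[dF(CF3)ppy]2(dtbbpy)PF6 (1 mol %), NiCl2·glyme (10 mol %), dtbbpy (15 mol %), Cs2CO3 (1.5 equiv), DMF, blue LEDs, rt
Reagents that add atoms: none
Why: Metallaphotoredox decarboxylative arylation: photo-oxidation of the carboxylate gives an α-oxy dioxolanyl radical that nickel couples at the carbon–iodine bond (the chloride is untouched) on the face anti to the neighbouring ester, so the retained tartrate centre sets the new aryl-bearing centre trans (expected dr ≥ 10:1).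

**Step 7**
Reactants: 13 4-bromobenzene-1,3-diol (4-bromoresorcinol)
Product: 14 1-bromo-2,4-bis(methoxymethoxy)benzene
Conditions: MOMCl (2.6 equiv), K2CO3 (4 equiv), acetone, reflux
Reagents that add atoms: chloromethyl methyl ether (MOMCl), COCCl
Why: MOM protection (Williamson O-alkylation) makes the bromide fit for bromine–lithium exchange, and the ortho MOM oxygen later stabilises the acyl-addition intermediate.

**Step 8**
Reactants: 14 1-bromo-2,4-bis(methoxymethoxy)benzene; 12 methyl (4R,5S)-5-[5-chloro-2-(methoxymethoxy)phenyl]-2,2-dimethyl-1,3-dioxolane-4-carboxylate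
Product: 17 [2,4-bis(methoxymethoxy)phenyl]{(4R,5S)-5-[5-chloro-2-(methoxymethoxy)phenyl]-2,2-dimethyl-1,3-dioxolan-4-yl}methanone, via aryllithium 15 (not isolated), via lithium hemiketal alkoxide 16 (not isolated)
Conditions: n-BuLi (1.05 equiv), THF, −78 °C, 30 min; cannulate into 12, THF, −78 °C; H2O quench at −78 °C
Reagents that add atoms: none
Why: Bromine–lithium exchange then nucleophilic acyl substitution: the tetrahedral adduct 16 is chelated by the α-dioxolane oxygen and the ortho MOM oxygen and survives at −78 °C, so the ketone is released only on quench; the trans-dioxolane centres are not touched.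

**Step 9**
Reactants: 17 [2,4-bis(methoxymethoxy)phenyl]{(4R,5S)-5-[5-chloro-2-(methoxymethoxy)phenyl]-2,2-dimethyl-1,3-dioxolan-4-yl}methanone
Product: 19 (2R,3R)-2-(5-chloro-2-hydroxyphenyl)-3,7-dihydroxy-2,3-dihydro-4H-chromen-4-one, via pentol 18 (not isolated)
Conditions: 3 M HCl in MeOH, 55 °C, 8 h
Reagents that add atoms: none
Why: Acid methanolysis removes the three MOM groups and the acetonide to give pentol 18, whose o-hydroxybenzylic carbinol is then displaced by the ketone's ortho phenol (acid-promoted cyclodehydration of the o-quinone-methide type); direct displacement inverts that carbon and any ionisation/reclosure equilibrates to the same diequatorial 2,3-trans ring, so the tartrate-derived C3 (R) fixes C2 as R.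

**Step 10**
Reactants: 19 (2R,3R)-2-(5-chloro-2-hydroxyphenyl)-3,7-dihydroxy-2,3-dihydro-4H-chromen-4-one
Product: 20 (2R,3R)-2-[5-chloro-2-(methoxymethoxy)phenyl]-3-hydroxy-7-(methoxymethoxy)-2,3-dihydro-4H-chromen-4-one
Conditions: MOMCl (2.2 equiv), i-Pr2NEt (3 equiv), CH2Cl2, 0 °C → rt
Reagents that add atoms: chloromethyl methyl ether (MOMCl), COCCl
Why: Chemoselective MOM protection (O-alkylation) of the two phenols over the hindered secondary ketol hydroxyl under a mild amine base; this blocks phenoxide-driven ring opening in the next step, and neither stereocentre is touched.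

**Step 11**
Reactants: 21 2-methylbut-1-en-3-yne
Product: 22 (E)-4,4,5,5-tetramethyl-2-(3-methylbuta-1,3-dien-1-yl)-1,3,2-dioxaborolane
Conditions: pinacolborane (1.05 equiv), Cp2Zr(H)Cl (5 mol %), Et3N (10 mol %), neat, 60 °C (sealed)
Reagents that add atoms: pinacolborane, [H]B1OC(C)(C)C(C)(C)O1
Why: Zirconium-catalysed syn-hydroboration of the terminal alkyne puts boron on the terminal carbon and gives the E-dienylboronate only.

**Step 12**
Reactants: 20 (2R,3R)-2-[5-chloro-2-(methoxymethoxy)phenyl]-3-hydroxy-7-(methoxymethoxy)-2,3-dihydro-4H-chromen-4-one; 22 (E)-4,4,5,5-tetramethyl-2-(3-methylbuta-1,3-dien-1-yl)-1,3,2-dioxaborolane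
Product: 23 (2R,3R)-3-hydroxy-7-(methoxymethoxy)-2-{2-(methoxymethoxy)-5-[(E)-3-methylbuta-1,3-dien-1-yl]phenyl}-2,3-dihydro-4H-chromen-4-one
Conditions: Pd(OAc)2 (5 mol %), SPhos (10 mol %), K3PO4 (2 equiv), THF/H2O 10:1, 50 °C, degassed
Reagents that add atoms: none
Why: Suzuki–Miyaura coupling: the SPhos-ligated palladium catalyst inserts into the electron-rich aryl chloride at moderate temperature, transmetalation keeps the E geometry, and the short, mildly basic, oxygen-free conditions spare the ketol centres.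

**Step 13**
Reactants: 7 (E)-3-[2,4-bis(methoxymethoxy)phenyl]-1-(5-hydroxy-2,2-dimethyl-2H-chromen-6-yl)prop-2-en-1-one; 23 (2R,3R)-3-hydroxy-7-(methoxymethoxy)-2-{2-(methoxymethoxy)-5-[(E)-3-methylbuta-1,3-dien-1-yl]phenyl}-2,3-dihydro-4H-chromen-4-one
Product: 24 (2R,3R)-2-{5-[(1R,5S,6R)-5-[2,4-bis(methoxymethoxy)phenyl]-6-(5-hydroxy-2,2-dimethyl-2H-chromene-6-carbonyl)-3-methylcyclohex-2-en-1-yl]-2-(methoxymethoxy)phenyl}-3-hydroxy-7-(methoxymethoxy)-2,3-dihydro-4H-chromen-4-one (all-trans adduct)
Conditions: Ag/SiO2 nanoparticles (from AgOTf and Bu4NBH4, 0.5 mol % Ag), CH2Cl2, 50 °C (sealed), 48 h; SiO2 chromatography, then preparative HPLC (C18)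
Reagents that add atoms: none
Why: Silver-nanoparticle-catalysed Diels–Alder cycloaddition of a 2'-hydroxychalcone: the diene's aryl and methyl groups give the ortho/para regiochemistry, the E-enone fixes aryl/aroyl trans and the exo transition state gives the all-trans triad (exo:endo expected about 1:2 to 1:1), while the distant (2R,3R) unit gives almost no facial bias, so the two exo adducts form about 1:1 and, being diastereomers thanks to the tartrate-derived centres, are separated on achiral phases to give 24 (about 10–15 % expected).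

**Step 14**
Reactants: 24 the all-trans tetra-MOM adduct
Product: 25 (2R,3R)-2-{5-[(1R,5S,6R)-5-(2,4-dihydroxyphenyl)-6-(5-hydroxy-2,2-dimethyl-2H-chromene-6-carbonyl)-3-methylcyclohex-2-en-1-yl]-2-hydroxyphenyl}-3,7-dihydroxy-2,3-dihydro-4H-chromen-4-one (CNP0204112.1)
Conditions: 3 M HCl (aq)/MeOH 1:5, 40 °C, 3 h
Reagents that add atoms: none
Why: Acid-catalysed acetal methanolysis removes the four MOM ethers under conditions milder than step 9; the trans-dihydroflavonol and the all-equatorial α-keto centre are already the thermodynamic configurations, and chromene and cyclohexene tolerate dilute acid at 40 °C.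

**Compound list**
1 | 2,4-dihydroxyacetophenone | CC(=O)c1ccc(O)cc1O | starting material
2 | 3-methylbut-2-enal (prenal) | CC(C)=CC=O | starting material
3 | 2-acetyl-3-hydroxy-6-(3-methylbut-2-enylidene)cyclohexa-2,4-dienone-type oxatriene (o-quinone methide from 1 and 2) | CC(=O)C1=C(O)C(=CC=C(C)C)C(=O)C=C1 | intermediate
4 | 1-(5-hydroxy-2,2-dimethyl-2H-chromen-6-yl)ethan-1-one | CC(=O)c1ccc2OC(C)(C)C=Cc2c1O | intermediate
5 | 2,4-dihydroxybenzaldehyde | O=Cc1ccc(O)cc1O | starting material
6 | 2,4-bis(methoxymethoxy)benzaldehyde | COCOc1ccc(C=O)c(OCOC)c1 | intermediate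
7 | (E)-3-[2,4-bis(methoxymethoxy)phenyl]-1-(5-hydroxy-2,2-dimethyl-2H-chromen-6-yl)prop-2-en-1-one | COCOc1ccc(/C=C/C(=O)c2ccc3OC(C)(C)C=Cc3c2O)c(OCOC)c1 | intermediate
8 | dimethyl (4R,5R)-2,2-dimethyl-1,3-dioxolane-4,5-dicarboxylate | COC(=O)[C@@H]1OC(C)(C)O[C@H]1C(=O)OC | starting material
9 | (4R,5R)-5-(methoxycarbonyl)-2,2-dimethyl-1,3-dioxolane-4-carboxylic acid | OC(=O)[C@@H]1OC(C)(C)O[C@H]1C(=O)OC | intermediate
10 | 4-chloro-2-iodophenol | Oc1ccc(Cl)cc1I | starting material
11 | 4-chloro-2-iodo-1-(methoxymethoxy)benzene | COCOc1ccc(Cl)cc1I | intermediate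
12 | methyl (4R,5S)-5-[5-chloro-2-(methoxymethoxy)phenyl]-2,2-dimethyl-1,3-dioxolane-4-carboxylate | COCOc1ccc(Cl)cc1[C@@H]1OC(C)(C)O[C@H]1C(=O)OC | intermediate
13 | 4-bromobenzene-1,3-diol | Oc1ccc(Br)c(O)c1 | starting material
14 | 1-bromo-2,4-bis(methoxymethoxy)benzene | COCOc1ccc(Br)c(OCOC)c1 | intermediate
15 | [2,4-bis(methoxymethoxy)phenyl]lithium | [Li]c1ccc(OCOC)cc1OCOC | intermediate
16 | lithium alkoxide of the methyl hemiketal from 15 and 12 (tetrahedral adduct, new carbinol centre undefined) | COCOc1ccc(Cl)cc1[C@@H]1OC(C)(C)O[C@H]1C([O-])(OC)c1ccc(OCOC)cc1OCOC.[Li+] | intermediate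
17 | [2,4-bis(methoxymethoxy)phenyl]{(4R,5S)-5-[5-chloro-2-(methoxymethoxy)phenyl]-2,2-dimethyl-1,3-dioxolan-4-yl}methanone | COCOc1ccc(Cl)cc1[C@@H]1OC(C)(C)O[C@H]1C(=O)c1ccc(OCOC)cc1OCOC | intermediate
18 | (2R,3S)-3-(5-chloro-2-hydroxyphenyl)-1-(2,4-dihydroxyphenyl)-2,3-dihydroxypropan-1-one | Oc1ccc(Cl)cc1[C@H](O)[C@@H](O)C(=O)c1ccc(O)cc1O | intermediate
19 | (2R,3R)-2-(5-chloro-2-hydroxyphenyl)-3,7-dihydroxy-2,3-dihydro-4H-chromen-4-one | Oc1ccc(Cl)cc1[C@H]1Oc2cc(O)ccc2C(=O)[C@@H]1O | intermediate
20 | (2R,3R)-2-[5-chloro-2-(methoxymethoxy)phenyl]-3-hydroxy-7-(methoxymethoxy)-2,3-dihydro-4H-chromen-4-one | COCOc1ccc(Cl)cc1[C@H]1Oc2cc(OCOC)ccc2C(=O)[C@@H]1O | intermediate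
21 | 2-methylbut-1-en-3-yne | CC(=C)C#C | starting material
22 | (E)-4,4,5,5-tetramethyl-2-(3-methylbuta-1,3-dien-1-yl)-1,3,2-dioxaborolane | CC(=C)/C=C/B1OC(C)(C)C(C)(C)O1 | intermediate
23 | (2R,3R)-3-hydroxy-7-(methoxymethoxy)-2-{2-(methoxymethoxy)-5-[(E)-3-methylbuta-1,3-dien-1-yl]phenyl}-2,3-dihydro-4H-chromen-4-one | COCOc1ccc(/C=C/C(C)=C)cc1[C@H]1Oc2cc(OCOC)ccc2C(=O)[C@@H]1O | intermediate
24 | all-trans tetra-MOM adduct, (2R,3R)-dihydroflavonol with (1R,5S,6R)-cyclohexenyl (name in step 13) | CC1=C[C@@H](c2ccc(OCOC)c([C@H]3Oc4cc(OCOC)ccc4C(=O)[C@@H]3O)c2)[C@H](C(=O)c2ccc3c(c2O)C=CC(C)(C)O3)[C@@H](c2ccc(OCOC)cc2OCOC)C1 | intermediate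
25 | CNP0204112.1 (name in step 14) | CC1=C[C@@H](c2ccc(O)c([C@H]3Oc4cc(O)ccc4C(=O)[C@@H]3O)c2)[C@H](C(=O)c2ccc3c(c2O)C=CC(C)(C)O3)[C@@H](c2ccc(O)cc2O)C1 | target

**Step count and risks**
Total steps: 14. Longest linear sequence: 8 steps (8 → 9 → 12 → 17 → 19 → 20 → 23 → 24 → 25).

Most likely to fail, first: step 13. The exo mode is usually the minor one and the dihydroflavonol centres sit too far from the diene to bias the face, so 24 is at best a quarter of the adduct mixture and must be separated from a close diastereomer. The fallback sets out from 7 and 23 and uses a boron template, so that the (2R,3R) unit sits next to the dienophile. B(OPh)3 (1 equiv, 4 Å sieves, PhCF3, rt) exchanges two phenoxides for the chromene phenol of 7 and the C3 hydroxyl of 23, giving the mixed phenyl borate diester F4 (not isolated), in which the chalcone carbonyl is also bound to boron. The [4+2] then runs inside this complex at 40–60 °C. Aqueous NH4Cl hydrolyses the borate and the route is rejoined at 24.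

Second: step 9. Ionisation at the benzylic carbon next to a ketol could instead give a 1,2-diketone (hydride shift) or a ketal through the ring B phenol. The fallback sets out from 17. HCl/MeOH at room temperature is stopped at the pentol 18, which is isolated. MOMCl (2.1 equiv)/K2CO3 in acetone caps only the two non-chelated phenols and gives (2R,3S)-3-[5-chloro-2-(methoxymethoxy)phenyl]-2,3-dihydroxy-1-[2-hydroxy-4-(methoxymethoxy)phenyl]propan-1-one F1. An intramolecular Mitsunobu etherification (PPh3, DIAD, THF, 0 °C) then displaces the activated benzylic hydroxyl by the chelated phenol with clean inversion. This gives 20 directly, where the route is rejoined.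

Third: step 12. The ketol/pyranone ring can open or epimerise under aqueous base, and the electron-rich aryl chloride is slow. The fallback sets out from 17, which has no base-sensitive ring. Suzuki coupling with 22 (same catalyst, 80 °C) gives the diene ketone [2,4-bis(methoxymethoxy)phenyl]{(4R,5S)-5-[2-(methoxymethoxy)-5-((E)-3-methylbuta-1,3-dien-1-yl)phenyl]-2,2-dimethyl-1,3-dioxolan-4-yl}methanone F2. Cycloaddition with 7 under the step 13 conditions and the same separation gives the all-trans (1R,5S,6R) cyclohexene adduct of F2 and 7 F3. Finally 3 M HCl in MeOH at 55 °C removes five MOM groups and the acetonide and closes the dihydroflavonol ring, coming back to the route at 25.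

**Further compounds**
F1 | step 9 | (2R,3S)-3-[5-chloro-2-(methoxymethoxy)phenyl]-2,3-dihydroxy-1-[2-hydroxy-4-(methoxymethoxy)phenyl]propan-1-one | COCOc1ccc(Cl)cc1[C@H](O)[C@@H](O)C(=O)c1ccc(OCOC)cc1O
F2 | step 12 | [2,4-bis(methoxymethoxy)phenyl]{(4R,5S)-5-[2-(methoxymethoxy)-5-((E)-3-methylbuta-1,3-dien-1-yl)phenyl]-2,2-dimethyl-1,3-dioxolan-4-yl}methanone | COCOc1ccc(/C=C/C(C)=C)cc1[C@@H]1OC(C)(C)O[C@H]1C(=O)c1ccc(OCOC)cc1OCOC
F3 | step 12 | all-trans (1R,5S,6R) cyclohexene adduct of F2 and 7 | CC1=C[C@@H](c2ccc(OCOC)c([C@@H]3OC(C)(C)O[C@H]3C(=O)c3ccc(OCOC)cc3OCOC)c2)[C@H](C(=O)c2ccc3c(c2O)C=CC(C)(C)O3)[C@@H](c2ccc(OCOC)cc2OCOC)C1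
F4 | step 13 | mixed phenyl borate diester of 7 (chromene 5-oxygen) and 23 (C3 oxygen) | COCOc1ccc(/C=C/C(=O)c2ccc3OC(C)(C)C=Cc3c2OB(Oc2ccccc2)O[C@H]2C(=O)c3ccc(OCOC)cc3O[C@@H]2c2cc(/C=C/C(C)=C)ccc2OCOC)c(OCOC)c1
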